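**Retrosynthetic overview**
1. Target 23 ← unmasking (C8 nitrile → formyl, two MOM ethers off) ← (3R)-isoflavan nitrile 20 ← removal of the temporary C4 oxygen ← cis-(3R,4R)-isoflavan-4-ol 18 ← transfer hydrogenation with dynamic kinetic resolution of racemic isoflavanone 17.
2. Ring C of 17 is closed in one operation from the open 2-fluorodeoxybenzoin 15 and formaldehyde: aldol at C3 (bond C2–C3), then SNAr of the new alkoxide on C8a (bond O1–C8a).
3. Enabling feature: in ring A, C8a lies between C8, which bears the future formyl carbon (carried as a nitrile), and C4a, which bears C4 (carried as a ketone). Both ortho acceptors activate a C8a–F bond for SNAr, and the C4 ketone, with ring B on C3, makes C3–H acidic for the aldol and later mobile for the resolution.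
4. 15 ← arylmagnesium from bromide 5 (ring A, from 2,6-difluoro-4-methoxybenzonitrile 1) + Weinreb amide 13 (ring B with its dimethylpyran ring, from (2,4-dihydroxyphenyl)acetic acid 6 and 3-chloro-3-methylbut-1-yne 10).
5. Ring order: ring A is bought as the arene; the dimethylpyran ring on ring B is formed by propargyl ether Claisen rearrangement (step 8); ring C is formed in step 10.

Key step: step 10

Remark: isoflavan numbering is used (O1, C2, C3, C4, C4a, C5–C8, C8a; ring B C1'–C6'), and the C3 stereocentre of the target is R. Compounds 1, 6 and 10 are taken to be commercial. The (R,R)-ligand in step 11 is chosen on the usual aryl/alkyl rule for this catalyst class.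

**Step 1**
Reactants: 1 2,6-difluoro-4-methoxybenzonitrile
Product: 3 2-fluoro-6-hydroxy-4-methoxybenzonitrile, via sulfonylethyl aryl ether 2 (not isolated)
Conditions: MeSO2CH2CH2OH, NaH, DMF, 0 °C to rt; then 1 M HCl
Reagents that add atoms: 2-(methylsulfonyl)ethanol, CS(=O)(=O)CCO
Why: SNAr of one of the two equivalent ortho-fluorines (activated by the nitrile) by the alkoxide, then E1cB loss of methyl vinyl sulfone, should give the phenoxide, which deactivates the ring against a second substitution and spares the nitrile from hydroxide.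

**Step 2**
Reactants: 3 2-fluoro-6-hydroxy-4-methoxybenzonitrile
Product: 4 3-bromo-2-fluoro-6-hydroxy-4-methoxybenzonitrile
Conditions: NBS, MeCN, 0 °C
Reagents that add atoms: N-bromosuccinimide, O=C1CCC(=O)N1Br
Why: electrophilic aromatic bromination is expected para to the free phenol (and ortho to OMe), at the carbon flanked by the small fluorine, in preference to the position between OH and OMe.

**Step 3**
Reactants: 4 3-bromo-2-fluoro-6-hydroxy-4-methoxybenzonitrile
Product: 5 3-bromo-2-fluoro-4-methoxy-6-(methoxymethoxy)benzonitrile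
Conditions: MOMCl, iPr2NEt, CH2Cl2, 0 °C to rt
Reagents that add atoms: chloromethyl methyl ether, COCCl
Why: O-alkylation of the acidic phenol gives the MOM ether, which is stable to bases, organomagnesium reagents, fluoride and hydride and is removed by acid at the end.

**Step 4**
Reactants: 6 (2,4-dihydroxyphenyl)acetic acid
Product: 7 6-hydroxy-1-benzofuran-2(3H)-one
Conditions: TsOH·H2O (cat.), toluene, reflux (Dean–Stark)
Reagents that add atoms: none
Why: acid-catalysed lactonisation of the 2-hydroxyphenylacetic acid ties up the ortho OH (the later pyran oxygen) and the acid together and leaves only the para OH free.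

**Step 5**
Reactants: 7 6-hydroxy-1-benzofuran-2(3H)-one
Product: 8 6-(methoxymethoxy)-1-benzofuran-2(3H)-one
Conditions: MOMCl, iPr2NEt, CH2Cl2, 0 °C
Reagents that add atoms: chloromethyl methyl ether, COCCl
Why: MOM ether formation on the only free phenol, with a mild amine base that should leave the enolisable aryl lactone intact.

**Step 6**
Reactants: 8 6-(methoxymethoxy)-1-benzofuran-2(3H)-one
Product: 9 2-[2-hydroxy-4-(methoxymethoxy)phenyl]-N-methoxy-N-methylacetamide
Conditions: MeNH(OMe)·HCl, AlMe3, CH2Cl2, 0 °C to rt; then 0.5 M HCl, 0 °C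
Reagents that add atoms: N,O-dimethylhydroxylamine hydrochloride, CNOC.Cl
Why: Weinreb aminolysis of the activated aryl ester with the aluminium amide opens the lactone and frees only the phenol ortho to the side chain.

**Step 7**
Reactants: 9 2-[2-hydroxy-4-(methoxymethoxy)phenyl]-N-methoxy-N-methylacetamide; 10 3-chloro-3-methylbut-1-yne
Product: 11 N-methoxy-2-[4-(methoxymethoxy)-2-(2-methylbut-3-yn-2-yloxy)phenyl]-N-methylacetamide
Conditions: K2CO3, KI, DMF, 60 °C
Reagents that add atoms: none
Why: O-alkylation of the single free phenol with the tertiary propargylic chloride is the standard entry to 1,1-dimethylpropargyl aryl ethers.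

**Step 8**
Reactants: 11 N-methoxy-2-[4-(methoxymethoxy)-2-(2-methylbut-3-yn-2-yloxy)phenyl]-N-methylacetamide
Product: 13 N-methoxy-2-[5-(methoxymethoxy)-2,2-dimethyl-2H-chromen-8-yl]-N-methylacetamide, via allenylphenol 12 (not isolated)
Conditions: PhNEt2, 150 °C
Reagents that add atoms: none
Why: aromatic propargyl Claisen rearrangement, in which the [3,3] shift can only go to the free ortho carbon C3' between the two oxygens, followed by enolisation, 1,5-hydrogen shift and oxa-6π electrocyclisation, should give the 2,2-dimethyl-2H-chromene with its oxygen on C2'.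

**Step 9**
Reactants: 5 3-bromo-2-fluoro-4-methoxy-6-(methoxymethoxy)benzonitrile; 13 N-methoxy-2-[5-(methoxymethoxy)-2,2-dimethyl-2H-chromen-8-yl]-N-methylacetamide
Product: 15 2-fluoro-4-methoxy-6-(methoxymethoxy)-3-{[5-(methoxymethoxy)-2,2-dimethyl-2H-chromen-8-yl]acetyl}benzonitrile, via arylmagnesium chloride 14 (not isolated)
Conditions: 5, iPrMgCl·LiCl, THF, −20 °C; then 13, −20 to 0 °C; then 0.5 M HCl, 0 °C
Reagents that add atoms: none
Why: bromine–magnesium exchange (accelerated by the flanking F and OMe and tolerated by the nitrile) followed by Weinreb ketone synthesis should stop at the ketone, provided the mixture stays at or below 0 °C so that the ortho-fluoro arylmagnesium does not lose MgClF to an aryne.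

**Step 10**
Reactants: 15 2-fluoro-4-methoxy-6-(methoxymethoxy)-3-{[5-(methoxymethoxy)-2,2-dimethyl-2H-chromen-8-yl]acetyl}benzonitrile
Product: 17 rac-5-methoxy-7-(methoxymethoxy)-3-[5-(methoxymethoxy)-2,2-dimethyl-2H-chromen-8-yl]-4-oxochromane-8-carbonitrile, via hydroxymethyl ketone 16 (not isolated)
Conditions: (CH2O)n (1.3 equiv), K2CO3, DMF, 0 °C to rt
Reagents that add atoms: formaldehyde (from paraformaldehyde), C=O
Why: Proposed new method: K2CO3 forms the C3 enolate of 15 (acidified by the C4 ketone and ring B), which adds to formaldehyde to give the alkoxide of 16 (bond C2–C3), and this alkoxide attacks C8a, whose fluoride is activated by the ortho nitrile on C8 and the ortho ketone on C4a, in an addition–elimination that forms O1–C8a and expels fluoride. The closest known reaction types are the paraformaldehyde/base annulation of 2-hydroxydeoxybenzoins to isoflavanones and base-mediated tandem aldol/SNAr or Michael/SNAr annulations of 2-fluoroaryl ketones; the new element is their merger, so that the aldol alkoxide and not a phenol makes the aryl ether bond. Ring C closes in a 6-exo-trig SNAr mode through a Meisenheimer intermediate. C3 is formed as a racemate and is deliberately left epimerisable next to the C4 ketone, so no control is needed here and its configuration is set in step 11. The step needs attack at C8a rather than at the C5 methoxy carbon (also ortho to the ketone) and a single hydroxymethylation. Fluoride as leaving group with double ortho activation should secure the first, and the fast irreversible ring closure together with the reversibility of any second aldol on 17 should secure the second.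

**Step 11**
Reactants: 17 rac-5-methoxy-7-(methoxymethoxy)-3-[5-(methoxymethoxy)-2,2-dimethyl-2H-chromen-8-yl]-4-oxochromane-8-carbonitrile
Product: 18 (3R,4R)-4-hydroxy-5-methoxy-7-(methoxymethoxy)-3-[5-(methoxymethoxy)-2,2-dimethyl-2H-chromen-8-yl]chromane-8-carbonitrile
Conditions: RuCl(p-cymene)[(R,R)-TsDPEN] (3 mol %), HCO2H/Et3N (2:3), EtOAc, 40 °C
Reagents that add atoms: none
Why: Noyori-type asymmetric transfer hydrogenation under dynamic kinetic resolution, in which Et3N epimerises C3 through the enol faster than reduction and the (R,R)-catalyst is expected to deliver hydride to the C4 carbonyl of the (3R)-ketone with its usual aryl/alkyl sense (4R) and anti to the C3 aryl group, so that C3 (R) and the temporary C4 (R) centre are set together as the cis alcohol.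

**Step 12**
Reactants: 18 (3R,4R)-4-hydroxy-5-methoxy-7-(methoxymethoxy)-3-[5-(methoxymethoxy)-2,2-dimethyl-2H-chromen-8-yl]chromane-8-carbonitrile
Product: 19 O-{(3R,4R)-8-cyano-5-methoxy-7-(methoxymethoxy)-3-[5-(methoxymethoxy)-2,2-dimethyl-2H-chromen-8-yl]chroman-4-yl} S-methyl carbonodithioate
Conditions: NaH, CS2, THF, 0 °C; then MeI
Reagents that add atoms: carbon disulfide, S=C=S; iodomethane, CI
Why: xanthate formation from the secondary benzylic alkoxide is standard, C3–H is no longer acidic, and the anti arrangement of C4–O and C3–H in the cis alcohol disfavours Chugaev syn-elimination.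

**Step 13**
Reactants: 19 O-{(3R,4R)-8-cyano-5-methoxy-7-(methoxymethoxy)-3-[5-(methoxymethoxy)-2,2-dimethyl-2H-chromen-8-yl]chroman-4-yl} S-methyl carbonodithioate
Product: 20 (3R)-5-methoxy-7-(methoxymethoxy)-3-[5-(methoxymethoxy)-2,2-dimethyl-2H-chromen-8-yl]chromane-8-carbonitrile
Conditions: Bu3SnH, AIBN (cat.), toluene, 90 °C
Reagents that add atoms: none
Why: Barton–McCombie deoxygenation through the benzylic C4 radical removes the temporary C4 centre under neutral conditions that should leave the chromene double bond, the MOM ethers, the nitrile and the C3 centre (still R) untouched.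

**Step 14**
Reactants: 20 (3R)-5-methoxy-7-(methoxymethoxy)-3-[5-(methoxymethoxy)-2,2-dimethyl-2H-chromen-8-yl]chromane-8-carbonitrile
Product: 23 (3R)-7-hydroxy-3-(5-hydroxy-2,2-dimethyl-2H-chromen-8-yl)-5-methoxychromane-8-carbaldehyde (target), via aldimine 21 (not isolated), via bis-MOM aldehyde 22 (not isolated)
Conditions: iBu2AlH, toluene, −78 to 0 °C; then MeOH, 3 M HCl, THF, 40 °C
Reagents that add atoms: water, O
Why: single hydride addition of iBu2AlH to the aryl nitrile gives the aldimine, and the dilute methanolic acid needed to hydrolyse it to the C8 aldehyde should also cleave both MOM acetals, conditions under which 2,2-dimethylchromenes are normally stable and C3 is not epimerisable.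

**Compound list**
1 | 2,6-difluoro-4-methoxybenzonitrile | COc1cc(F)c(C#N)c(F)c1 | starting material
2 | 2-fluoro-4-methoxy-6-[2-(methylsulfonyl)ethoxy]benzonitrile | COc1cc(F)c(C#N)c(OCCS(C)(=O)=O)c1 | intermediate
3 | 2-fluoro-6-hydroxy-4-methoxybenzonitrile | COc1cc(O)c(C#N)c(F)c1 | intermediate
4 | 3-bromo-2-fluoro-6-hydroxy-4-methoxybenzonitrile | COc1cc(O)c(C#N)c(F)c1Br | intermediate
5 | 3-bromo-2-fluoro-4-methoxy-6-(methoxymethoxy)benzonitrile | COCOc1cc(OC)c(Br)c(F)c1C#N | intermediate
6 | (2,4-dihydroxyphenyl)acetic acid | OC(=O)Cc1ccc(O)cc1O | starting material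
7 | 6-hydroxy-1-benzofuran-2(3H)-one | O=C1Cc2ccc(O)cc2O1 | intermediate
8 | 6-(methoxymethoxy)-1-benzofuran-2(3H)-one | COCOc1ccc2CC(=O)Oc2c1 | intermediate
9 | 2-[2-hydroxy-4-(methoxymethoxy)phenyl]-N-methoxy-N-methylacetamide | CON(C)C(=O)Cc1ccc(OCOC)cc1O | intermediate
10 | 3-chloro-3-methylbut-1-yne | CC(C)(Cl)C#C | starting material
11 | N-methoxy-2-[4-(methoxymethoxy)-2-(2-methylbut-3-yn-2-yloxy)phenyl]-N-methylacetamide | CON(C)C(=O)Cc1ccc(OCOC)cc1OC(C)(C)C#C | intermediate
12 | 2-[2-hydroxy-4-(methoxymethoxy)-3-(3-methylbuta-1,2-dien-1-yl)phenyl]-N-methoxy-N-methylacetamide | CON(C)C(=O)Cc1ccc(OCOC)c(C=C=C(C)C)c1O | intermediate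
13 | N-methoxy-2-[5-(methoxymethoxy)-2,2-dimethyl-2H-chromen-8-yl]-N-methylacetamide | CON(C)C(=O)Cc1ccc(OCOC)c2c1OC(C)(C)C=C2 | intermediate
14 | [3-cyano-2-fluoro-6-methoxy-4-(methoxymethoxy)phenyl]magnesium chloride (LiCl complex) | COCOc1cc(OC)c([Mg]Cl)c(F)c1C#N | intermediate
15 | 2-fluoro-4-methoxy-6-(methoxymethoxy)-3-{[5-(methoxymethoxy)-2,2-dimethyl-2H-chromen-8-yl]acetyl}benzonitrile | COc1cc(OCOC)c(C#N)c(F)c1C(=O)Cc1ccc(OCOC)c2c1OC(C)(C)C=C2 | intermediate
16 | rac-2-fluoro-3-{3-hydroxy-2-[5-(methoxymethoxy)-2,2-dimethyl-2H-chromen-8-yl]propanoyl}-4-methoxy-6-(methoxymethoxy)benzonitrile | COc1cc(OCOC)c(C#N)c(F)c1C(=O)C(CO)c1ccc(OCOC)c2c1OC(C)(C)C=C2 | intermediate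
17 | rac-5-methoxy-7-(methoxymethoxy)-3-[5-(methoxymethoxy)-2,2-dimethyl-2H-chromen-8-yl]-4-oxochromane-8-carbonitrile | COc1cc(OCOC)c(C#N)c2c1C(=O)C(c1ccc(OCOC)c3c1OC(C)(C)C=C3)CO2 | intermediate
18 | (3R,4R)-4-hydroxy-5-methoxy-7-(methoxymethoxy)-3-[5-(methoxymethoxy)-2,2-dimethyl-2H-chromen-8-yl]chromane-8-carbonitrile (cis) | COc1cc(OCOC)c(C#N)c2c1[C@H](O)[C@H](c1ccc(OCOC)c3c1OC(C)(C)C=C3)CO2 | intermediate
19 | O-{(3R,4R)-8-cyano-5-methoxy-7-(methoxymethoxy)-3-[5-(methoxymethoxy)-2,2-dimethyl-2H-chromen-8-yl]chroman-4-yl} S-methyl carbonodithioate | COc1cc(OCOC)c(C#N)c2c1[C@H](OC(=S)SC)[C@H](c1ccc(OCOC)c3c1OC(C)(C)C=C3)CO2 | intermediate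
20 | (3R)-5-methoxy-7-(methoxymethoxy)-3-[5-(methoxymethoxy)-2,2-dimethyl-2H-chromen-8-yl]chromane-8-carbonitrile | COc1cc(OCOC)c(C#N)c2c1C[C@H](c1ccc(OCOC)c3c1OC(C)(C)C=C3)CO2 | intermediate
21 | 1-{(3R)-5-methoxy-7-(methoxymethoxy)-3-[5-(methoxymethoxy)-2,2-dimethyl-2H-chromen-8-yl]chroman-8-yl}methanimine | COc1cc(OCOC)c(C=N)c2c1C[C@H](c1ccc(OCOC)c3c1OC(C)(C)C=C3)CO2 | intermediate
22 | (3R)-5-methoxy-7-(methoxymethoxy)-3-[5-(methoxymethoxy)-2,2-dimethyl-2H-chromen-8-yl]chromane-8-carbaldehyde | COc1cc(OCOC)c(C=O)c2c1C[C@H](c1ccc(OCOC)c3c1OC(C)(C)C=C3)CO2 | intermediate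
23 | (3R)-7-hydroxy-3-(5-hydroxy-2,2-dimethyl-2H-chromen-8-yl)-5-methoxychromane-8-carbaldehyde | COc1cc(O)c(C=O)c2c1C[C@H](c1ccc(O)c3c1OC(C)(C)C=C3)CO2 | target

**Step count**
Total steps: 14. Longest linear sequence: 11 steps (steps 4 to 14, from 6).

**Steps most likely to fail**

Step 10 (proposed method). The aldol adduct may dehydrate and dimerise by conjugate addition, or be hydroxymethylated twice, before ring closure; adventitious hydroxide may also displace the activated fluoride intermolecularly. The fallback sets out from 15 and separates the two bond formations with known chemistry. Soft enolisation (TMSCl, NaI, Et3N, MeCN) should give the trimethylsilyl enol ether F1. A lanthanide-triflate-catalysed aqueous Mukaiyama aldol with formalin (Yb(OTf)3, THF/H2O, rt) should then give the hydroxymethyl ketone 16, now isolated. Ring closure by intramolecular SNAr (K2CO3, DMF, rt) returns to the route at 17.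

Step 11. Epimerisation of C3 may be too slow relative to reduction, or hydride transfer to the hindered peri-methoxy ketone too sluggish, which would erode diastereo- and enantioselectivity. The fallback sets out from 17 and does not depend on in-flask racemisation. Corey–Bakshi–Shibata reduction ((S)-2-methyl-CBS-oxazaborolidine, catecholborane, toluene, −40 °C) should fix C4 as R on both enantiomers of the ketone, giving 18 together with the trans-(3S,4R) alcohol F4. The two diastereomers are separated by chromatography, and the route is rejoined at 18. F4 is oxidised (Dess–Martin periodinane) to the (3S)-ketone F5, which Et3N racemises to 17 for recycling.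

Step 9. The hindered, basic arylmagnesium may deprotonate the arylacetamide at its α-carbon instead of adding, and may lose fluoride to an aryne if warming is needed. The fallback sets out from 13 and 5 and uses a faster electrophile. Reduction of 13 (LiAlH4, THF, −40 °C) should give the arylacetaldehyde F2, to which the arylmagnesium 14 (from 5 as in step 9) adds at −40 °C to give the secondary alcohol F3. Oxidation (Dess–Martin periodinane, CH2Cl2) returns to the route at 15.

**Further compounds**
F1 | step 10 | (Z)-2-fluoro-4-methoxy-6-(methoxymethoxy)-3-{2-[5-(methoxymethoxy)-2,2-dimethyl-2H-chromen-8-yl]-1-(trimethylsilyloxy)ethenyl}benzonitrile | COc1cc(OCOC)c(C#N)c(F)c1/C(O[Si](C)(C)C)=C/c1ccc(OCOC)c2c1OC(C)(C)C=C2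
F2 | step 9 | [5-(methoxymethoxy)-2,2-dimethyl-2H-chromen-8-yl]acetaldehyde | O=CCc1ccc(OCOC)c2c1OC(C)(C)C=C2
F3 | step 9 | rac-2-fluoro-3-{1-hydroxy-2-[5-(methoxymethoxy)-2,2-dimethyl-2H-chromen-8-yl]ethyl}-4-methoxy-6-(methoxymethoxy)benzonitrile | COc1cc(OCOC)c(C#N)c(F)c1C(O)Cc1ccc(OCOC)c2c1OC(C)(C)C=C2
F4 | step 11 | (3S,4R)-4-hydroxy-5-methoxy-7-(methoxymethoxy)-3-[5-(methoxymethoxy)-2,2-dimethyl-2H-chromen-8-yl]chromane-8-carbonitrile (trans) | COc1cc(OCOC)c(C#N)c2c1[C@H](O)[C@@H](c1ccc(OCOC)c3c1OC(C)(C)C=C3)CO2
F5 | step 11 | (3S)-5-methoxy-7-(methoxymethoxy)-3-[5-(methoxymethoxy)-2,2-dimethyl-2H-chromen-8-yl]-4-oxochromane-8-carbonitrile | COc1cc(OCOC)c(C#N)c2c1C(=O)[C@@H](c1ccc(OCOC)c3c1OC(C)(C)C=C3)CO2
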